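A small charge of Q has to carry X through itself more than once, so I turned the question round: how fast must each Q work for G to draw level with X at the end?

| setting | violet | blue | south | north |
|---|---|---|---|---|
| X | 1.2 M | 0.80 M | 0.80 M | 0.80 M |
| J | 0.80 M | 0.40 M | 0.800 M | 0.800 M |
| Q | 96 mM | 96 mM | 96 mM | 240 mM |
| remark | run made earlier | run made earlier |  |  |
| time |  |  | 50 min | 50 min |

| run | time / min | X / % | D / % | L / % | G / % | E / % |
|---|---|---|---|---|---|---|
| violet | 1.00 | 96.3 | 2.4 | 1.0 | 0 | 0.6 |
| violet | 2.50 | 93.7 | 2.6 | 2.1 | 0.6 | 1.4 |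
| violet | 5.00 | 91.3 | 1.9 | 3.3 | 2.8 | 0.1 |
| violet | 8.00 | 89.4 | 1.5 | 3.6 | 3.7 | 0 |
| violet | 10.0 | 88.9 | 1.1 | 3.3 | 5.5 | 0 |
| violet | 15.0 | 85.0 | 2.2 | 4.5 | 8.5 | 0.6 |
| violet | 20.0 | 81.5 | 1.7 | 2.9 | 10.9 | 1.5 |
| blue | 2.50 | 92.1 | 4.5 | 2.0 | 0.4 | 0.4 |
| blue | 5.00 | 90.4 | 4.6 | 3.2 | 2.0 | 0.2 |
| blue | 8.00 | 88.3 | 3.3 | 4.1 | 4.2 | 0.6 |
| blue | 10.0 | 87.1 | 4.2 | 5.0 | 5.8 | 0 |
| blue | 12.0 | 85.9 | 3.7 | 3.9 | 6.6 | 0.1 |
| blue | 15.0 | 85.0 | 3.2 | 3.8 | 8.7 | 0.3 |
| blue | 20.0 | 81.4 | 3.1 | 3.0 | 11.5 | 1.5 |

(scatter of a reading: 0.5 percentage points)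

1. which of these there is most of at the end, counted by the X in it, south (L / E / X / G / D)
2. which of these there is most of at the end, counted by the X in it, north (L / E / X / G / D)
3. amount of the one of these that there is most of at the end, in percent of the X charged, south
4. amount of the one of these that there is most of at the end, in percent of the X charged, north

- steps that have been proposed: X + Q <-> D; J + D <-> L; L -> Q + G; J + G -> E; Q <-> Z
- no earlier run changes the charge of Q; that part of a forecast is a guess

I reckoned in fractions of the X charged. Q is 0.120 of that charge in south and 0.300 in north. X and G share what remains after a small correction, which I took from two readings. D and L held 6.10 % at the end of the blue run, which has south's X charge. E read 1.5 % at the end of the violet run, which has south's J charge, and because the proposed steps make E from G, I let it grow with the square of time: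

E at 50 min: 9.38 %; correction: 15.5 %

This is rough, and I kept it for north too. Level means that G holds half of the remainder, 42.3 %. Dividing by the Q fraction and the time gives the demand, the G each Q charged must make per minute, a required turnover frequency:

south: 0.0704 /min; north: 0.0282 /min

Between their readings at 10.0 min and 20.0 min, the earlier runs showed:

blue: 0.0475 /min; violet: 0.0675 /min

Both readings fell short of south's demand, violet narrowly and with more X than south, so I expected X to stay ahead there. North's demand stood below the blue pace, so I expected G ahead, though no earlier run changed Q.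

The forecast gave X at 61 % for south and G at 56 % for north, adding: “The Q scaling is an extrapolation”.

The flasks gave X at 57.4 % in south and G at 57.2 % in north.

    X + Q ⇌ D (K = 3.60 /M, k = 0.0110 /M/s)
    J + D ⇌ L (K = 74.0 /M, k = 0.0110 /M/s)
    L → Q + G (k = 0.00310 /s)
    J + G → E (k = 3.10 × 10⁻⁴ /M/s)
    Q ⇌ Z (K = 1.60, k = 9.00 × 10⁻⁴ /s)

Over 50 min, each Q charged in south made G at a mean 0.0490 /min, less than the demand of 0.0704 /min, while north's mean of 0.0381 /min was more than its 0.0282 /min. The one-step first-order fit to the G and X readings, with all reacted X read as G, puts X and G level at 153 mM of Q, and the flask like north but with 0.060 M of Q, facing a demand of 0.113 /min, delivered 0.0514 /min and ended with X ahead, at 71.1 %.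

The numbers in the tables were generated by integration on assumed constants.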